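Remark on the chemistry: the SMILES is read as the 5E alkylidene (side-chain carbon C7 cis to ring carbon C4, H cis to the ring oxygen) with an S methyl-bearing centre. This is the less stable enol-ether geometry, so it is set by a stereospecific event; aldol–dehydration and anti-oxymetalation would give 5Z.

**Plan**

Numbering: ring O1, C2 (C=O), C3 (CMe), C4 (COH), C5; chain C6 (=CH), C7 (CHMe), C8 to C14; then the two furans.
1. Cuts, in order: C2–C3 of the lactone; C8–C9 (sp3–sp2); C9=C10 and C11=C12; the furan–C14 and furan–CH2–furan bonds.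
2. Enabling feature: in the ring O1–C2(=O)–C3=C4(OH)–C5, C2 is a carbonic-acid-level carbon held by the enol oxygen O1 of the exocyclic C5=C6 bond, and C3 is the α-carbon of the C4 carbonyl. C2 can therefore ride on O1 as an enol carbonate and be handed to C3 by an enolate without touching C5=C6.
3. Forward: 3,4-dibromofuran to the bis-furan iododiene 12 (6 steps); (S)-Roche ester to alkyne, (E)-iodoalkene and (E)-enol carbonate iodide 28 (10 steps); Negishi union at C8–C9; the last step closes the tetronic acid, the only ring made, unprotected.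
4. Stereochemistry: C7 from (S)-Roche ester; 5E from syn-hydromagnesiation (H and Mg cis), carried with retention through C–I, C–Li and C–O; 11E from a stabilised Wittig reaction; 9E from Takai olefination, kept in the Pd coupling.

Key step: step 18

**Route**

Step 1
Reactants: 1 3,4-dibromofuran; 2 oxetane
Product: 4 3-(4-bromofuran-3-yl)propan-1-ol, via 4-bromo-3-furyllithium 3 (not isolated)
Conditions: n-BuLi (1.0 equiv), Et2O, −78 °C; 2, then BF3·OEt2, −78 °C; H2O
Reagents that add atoms: none
Why: Bromine–lithium exchange on one C–Br of the symmetric dibromide gives a 3-furyllithium that is stable below −40 °C and opens BF3-activated oxetane (Lewis-acid-promoted organolithium opening of a cyclic ether) to install the three-carbon arm.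

Step 2
Reactants: 4 3-(4-bromofuran-3-yl)propan-1-ol; 5 furan-3-carbaldehyde
Product: 7 [4-(3-hydroxypropyl)furan-3-yl](furan-3-yl)methanol (racemic carbinol), via dilithio alkoxide aryllithium 6 (not isolated)
Conditions: n-BuLi (2.1 equiv), THF, −78 °C; then 5; H2O
Reagents that add atoms: none
Why: The first equivalent of n-BuLi forms the alkoxide, the second effects Br–Li exchange, and the aryllithium adds 1,2 to the aldehyde, joining the two furans through one carbon.

Step 3
Reactants: 7 [4-(3-hydroxypropyl)furan-3-yl](furan-3-yl)methanol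
Product: 8 3-[4-(furan-3-ylmethyl)furan-3-yl]propan-1-ol
Conditions: Et3SiH, CF3CO2H, CH2Cl2, −20 to 0 °C; aq NaHCO3
Reagents that add atoms: none
Why: Ionic hydrogenation: the acid ionises only the doubly furyl-stabilised carbinol and the silane delivers hydride to the cation, leaving the primary alcohol.

Step 4
Reactants: 8 3-[4-(furan-3-ylmethyl)furan-3-yl]propan-1-ol
Product: 9 3-[4-(furan-3-ylmethyl)furan-3-yl]propanal
Conditions: Dess–Martin periodinane, CH2Cl2, 0 to 25 °C
Reagents that add atoms: none
Why: Dess–Martin oxidation stops at the aldehyde under near-neutral conditions that furans tolerate.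

Step 5
Reactants: 9 3-[4-(furan-3-ylmethyl)furan-3-yl]propanal; 10 2-(triphenylphosphoranylidene)propanal
Product: 11 (2E)-5-[4-(furan-3-ylmethyl)furan-3-yl]-2-methylpent-2-enal
Conditions: toluene, 80 °C
Reagents that add atoms: none
Why: Wittig olefination with the stabilised α-methyl ylide should give the (E)-2-methylenal (formyl group trans to the chain), which is the 11E bond of the target.

Step 6
Reactants: 11 (2E)-5-[4-(furan-3-ylmethyl)furan-3-yl]-2-methylpent-2-enal
Product: 12 3-(furan-3-ylmethyl)-4-[(3E,5E)-6-iodo-4-methylhexa-3,5-dien-1-yl]furan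
Conditions: CrCl2, CHI3, THF, 0 °C, dark
Reagents that add atoms: iodoform IC(I)I
Why: Takai iodo-olefination (geminal dichromium reagent from CHI3 and CrCl2) converts the aldehyde to the (E)-alkenyl iodide, setting the 9E bond.

Step 7
Reactants: 13 methyl (2S)-3-hydroxy-2-methylpropanoate
Product: 14 methyl (2S)-3-[(tert-butyldimethylsilyl)oxy]-2-methylpropanoate
Conditions: t-BuMe2SiCl, imidazole, DMF, 25 °C
Reagents that add atoms: tert-butyldimethylsilyl chloride CC(C)(C)[Si](C)(C)Cl
Why: Standard silylation of the primary alcohol; the stereocentre that becomes C7 is bought.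

Step 8
Reactants: 14 methyl (2S)-3-[(tert-butyldimethylsilyl)oxy]-2-methylpropanoate
Product: 15 (2S)-3-[(tert-butyldimethylsilyl)oxy]-2-methylpropanal
Conditions: i-Bu2AlH, CH2Cl2, −78 °C; aq potassium sodium tartrate
Reagents that add atoms: none
Why: Low-temperature hydride reduction stops at the aluminium hemiacetal, which gives the aldehyde on work-up; used crude, the α-centre should not epimerise.

Step 9
Reactants: 15 (2S)-3-[(tert-butyldimethylsilyl)oxy]-2-methylpropanal
Product: 16 tert-butyl(dimethyl){[(2R)-2-methylbut-3-yn-1-yl]oxy}silane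
Conditions: dimethyl (1-diazo-2-oxopropyl)phosphonate, K2CO3, MeOH, 0 to 25 °C
Reagents that add atoms: dimethyl (1-diazo-2-oxopropyl)phosphonate COP(=O)(OC)C(=[N+]=[N-])C(C)=O
Why: Seyferth–Gilbert homologation with the Ohira–Bestmann reagent gives the terminal alkyne under conditions mild enough to keep the α-methyl centre (descriptor changes to R by priority only).

Step 10
Reactants: 16 tert-butyl(dimethyl){[(2R)-2-methylbut-3-yn-1-yl]oxy}silane; 17 propanal
Product: 19 (6R)-7-[(tert-butyldimethylsilyl)oxy]-6-methylhept-4-yn-3-ol (both C3 epimers), via lithium acetylide 18 (not isolated)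
Conditions: n-BuLi, THF, −78 °C; then 17; H2O
Reagents that add atoms: none
Why: Acetylide 1,2-addition to the aldehyde; the carbinol centre forms as a mixture, which does not matter because it becomes the C4 carbonyl.

Step 11
Reactants: 19 (6R)-7-[(tert-butyldimethylsilyl)oxy]-6-methylhept-4-yn-3-ol
Product: 21 (4E,6R)-7-[(tert-butyldimethylsilyl)oxy]-4-iodo-6-methylhept-4-en-3-ol, via alkenylmagnesium chloride 20 (not isolated)
Conditions: i-BuMgCl (2.3 equiv), Cp2TiCl2 (5 mol %), Et2O, 0 to 25 °C; then I2, THF, −78 to 0 °C; H2O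
Reagents that add atoms: iodine II
Why: Titanocene-catalysed hydromagnesiation of a propargylic alcohol adds H and Mg syn with Mg on the carbon next to the alkoxide (chelate), and iodinolysis with retention puts the side chain cis to the carbinol carbon, which is the 5E relationship of the target.

Step 12
Reactants: 21 (4E,6R)-7-[(tert-butyldimethylsilyl)oxy]-4-iodo-6-methylhept-4-en-3-ol
Product: 22 (4E,6R)-3,7-bis[(tert-butyldimethylsilyl)oxy]-4-iodo-6-methylhept-4-ene
Conditions: t-BuMe2SiOSO2CF3, 2,6-lutidine, CH2Cl2, −78 to 0 °C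
Reagents that add atoms: tert-butyldimethylsilyl trifluoromethanesulfonate CC(C)(C)[Si](C)(C)OS(=O)(=O)C(F)(F)F
Why: Silyl triflate silylation protects the hindered allylic alcohol for the organolithium step.

Step 13
Reactants: 22 (4E,6R)-3,7-bis[(tert-butyldimethylsilyl)oxy]-4-iodo-6-methylhept-4-ene
Product: 25 (4E,6R)-3,7-bis[(tert-butyldimethylsilyl)oxy]-6-methylhept-4-en-4-yl methyl carbonate, via alkenyllithium 23 (not isolated), via lithium enolate 24 (not isolated)
Conditions: t-BuLi (2.1 equiv), Et2O, −78 °C; LiOOt-Bu (from t-BuOOH and n-BuLi, THF, −78 °C), −78 to −20 °C; then DMPU, ClCO2Me, −78 to 0 °C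
Reagents that add atoms: lithium tert-butyl peroxide [Li+].CC(C)(C)O[O-]; methyl chloroformate COC(=O)Cl
Why: I–Li exchange gives a configurationally stable alkenyllithium, oxygen transfer from the lithium peroxide (oxenoid oxidation of alkenyllithiums) gives the lithium enolate with retention of the C=C geometry, and the hard chloroformate acylates it on oxygen, so the carbonate oxygen stands where iodine stood.

Step 14
Reactants: 25 (4E,6R)-3,7-bis[(tert-butyldimethylsilyl)oxy]-6-methylhept-4-en-4-yl methyl carbonate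
Product: 26 (4E,6R)-3,7-dihydroxy-6-methylhept-4-en-4-yl methyl carbonate
Conditions: aq HF (48 %), MeCN, 0 to 25 °C; used at once
Reagents that add atoms: none
Why: Acidic fluoride cleaves both silyl ethers and should leave the enol carbonate, which is labile to base but not to dilute acid.

Step 15
Reactants: 26 (4E,6R)-3,7-dihydroxy-6-methylhept-4-en-4-yl methyl carbonate
Product: 27 (4E,6R)-7-hydroxy-6-methyl-3-oxohept-4-en-4-yl methyl carbonate
Conditions: MnO2 (activated, excess), CH2Cl2, 25 °C
Reagents that add atoms: none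
Why: MnO2 oxidises only the allylic secondary alcohol and leaves the saturated primary alcohol, which may rest on the new ketone as a six-membered hemiketal because chain and ketone are cis.

Step 16
Reactants: 27 (4E,6R)-7-hydroxy-6-methyl-3-oxohept-4-en-4-yl methyl carbonate
Product: 28 (4E,6R)-7-iodo-6-methyl-3-oxohept-4-en-4-yl methyl carbonate
Conditions: PPh3, I2, imidazole, CH2Cl2, 0 °C
Reagents that add atoms: iodine II
Why: Appel-type iodination of the primary alcohol (drained from the hemiketal equilibrium) uses no base strong enough to enolise the ketone.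

Step 17
Reactants: 28 (4E,6R)-7-iodo-6-methyl-3-oxohept-4-en-4-yl methyl carbonate; 12 3-(furan-3-ylmethyl)-4-[(3E,5E)-6-iodo-4-methylhexa-3,5-dien-1-yl]furan
Product: 30 (4E,6S,8E,10E)-13-[4-(furan-3-ylmethyl)furan-3-yl]-6,10-dimethyl-3-oxotrideca-4,8,10-trien-4-yl methyl carbonate, via alkylzinc iodide 29 (not isolated)
Conditions: Zn dust, LiCl, THF, 35 °C; then 12, Pd(PPh3)4 (5 mol %), THF, 25 °C, dark
Reagents that add atoms: none
Why: Zinc inserts into the primary C–I bond to give an alkylzinc iodide that tolerates ketone and carbonate, and the Negishi sp3–sp2 coupling keeps the geometry of the dienyl iodide (the descriptor at the methyl centre changes to S by priority only).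

Step 18
Reactants: 30 (4E,6S,8E,10E)-13-[4-(furan-3-ylmethyl)furan-3-yl]-6,10-dimethyl-3-oxotrideca-4,8,10-trien-4-yl methyl carbonate
Product: 33 (5E)-5-{(2S,4E,6E)-9-[4-(furan-3-ylmethyl)furan-3-yl]-2,6-dimethylnona-4,6-dien-1-ylidene}-4-hydroxy-3-methylfuran-2(5H)-one, via lithium ketone enolate 31 (not isolated), via lithium tetronate 32 (not isolated)
Conditions: LiN(SiMe3)2 (2.2 equiv), THF, −78 to −20 °C; then cold 0.5 M HCl; dark
Reagents that add atoms: none
Why: Proposed new method: LiN(SiMe3)2 removes an α′-proton of the ethyl ketone to give the cross-conjugated enolate 31, whose carbon C3 adds to the carbonate carbonyl carried by O1; the tetrahedral intermediate expels methoxide, so the methoxycarbonyl carbon passes from oxygen-bound carbonate to carbon and becomes the lactone carbonyl C2 while O1–C5 is never broken, and the furan-2,4-dione is deprotonated at once to tetronate 32 (an acid of pKa about 4), which makes the closure irreversible. The closest known reaction types are the Claisen acylation of ketone enolates by carbonates, the closure of 2-acylphenyl carbonates to 4-hydroxycoumarins (Baker–Venkataraman manifold) and the Dieckmann synthesis of tetronic acids from O-acylated α-hydroxy esters; the closure of a 2-(alkoxycarbonyloxy)enone to a 5-ylidene tetronic acid is not known to have been shown. The ring O1–C2–C3–C4–C5 closes in the 5-(enolendo)-exo-trig mode, the mode of the Dieckmann route to tetronic acids. No stereocentre is made: the 5E geometry and the S centre are those of 30, because neither C5=C6 nor the C7–H bond takes part. The step needs α′- over γ-deprotonation (loss of the C7 hydrogen would give a dienolate and scramble both stereo-elements), which the hindered amide base at −78 °C should secure by taking the accessible CH2 proton irreversibly, and C- over O-acylation, which is secured because O-attack leads only to a strained dialkylidene cyclic carbonate that can revert, whereas C-attack ends in the stabilised tetronate. The excess of base keeps the released methoxide from cleaving unreacted enol carbonate.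

**Compound list**

1 | 3,4-dibromofuran | Brc1cocc1Br | starting material
2 | oxetane | C1COC1 | starting material
3 | 4-bromo-3-furyllithium | [Li]c1cocc1Br | intermediate
4 | 3-(4-bromofuran-3-yl)propan-1-ol | OCCCc1cocc1Br | intermediate
5 | furan-3-carbaldehyde | O=Cc1ccoc1 | starting material
6 | lithium 3-(4-lithiofuran-3-yl)propan-1-olate | [Li]OCCCc1cocc1[Li] | intermediate
7 | [4-(3-hydroxypropyl)furan-3-yl](furan-3-yl)methanol (racemic) | OCCCc1cocc1C(O)c1ccoc1 | intermediate
8 | 3-[4-(furan-3-ylmethyl)furan-3-yl]propan-1-ol | OCCCc1cocc1Cc1ccoc1 | intermediate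
9 | 3-[4-(furan-3-ylmethyl)furan-3-yl]propanal | O=CCCc1cocc1Cc1ccoc1 | intermediate
10 | 2-(triphenylphosphoranylidene)propanal | CC(C=O)=P(c1ccccc1)(c1ccccc1)c1ccccc1 | starting material
11 | (2E)-5-[4-(furan-3-ylmethyl)furan-3-yl]-2-methylpent-2-enal | O=C/C(C)=C/CCc1cocc1Cc1ccoc1 | intermediate
12 | 3-(furan-3-ylmethyl)-4-[(3E,5E)-6-iodo-4-methylhexa-3,5-dien-1-yl]furan | I/C=C/C(C)=C/CCc1cocc1Cc1ccoc1 | intermediate
13 | methyl (2S)-3-hydroxy-2-methylpropanoate | COC(=O)[C@@H](C)CO | starting material
14 | methyl (2S)-3-[(tert-butyldimethylsilyl)oxy]-2-methylpropanoate | COC(=O)[C@@H](C)CO[Si](C)(C)C(C)(C)C | intermediate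
15 | (2S)-3-[(tert-butyldimethylsilyl)oxy]-2-methylpropanal | O=C[C@@H](C)CO[Si](C)(C)C(C)(C)C | intermediate
16 | tert-butyl(dimethyl){[(2R)-2-methylbut-3-yn-1-yl]oxy}silane | C#C[C@@H](C)CO[Si](C)(C)C(C)(C)C | intermediate
17 | propanal | CCC=O | starting material
18 | lithium acetylide of 16 | [Li]C#C[C@@H](C)CO[Si](C)(C)C(C)(C)C | intermediate
19 | (6R)-7-[(tert-butyldimethylsilyl)oxy]-6-methylhept-4-yn-3-ol (both C3 epimers) | CCC(O)C#C[C@@H](C)CO[Si](C)(C)C(C)(C)C | intermediate
20 | chloromagnesium alkoxide of the (4-chloromagnesio)alkene, H and Mg cis | CCC(O[Mg]Cl)/C([Mg]Cl)=C\[C@@H](C)CO[Si](C)(C)C(C)(C)C | intermediate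
21 | (4E,6R)-7-[(tert-butyldimethylsilyl)oxy]-4-iodo-6-methylhept-4-en-3-ol (both C3 epimers) | CCC(O)/C(I)=C\[C@@H](C)CO[Si](C)(C)C(C)(C)C | intermediate
22 | (4E,6R)-3,7-bis[(tert-butyldimethylsilyl)oxy]-4-iodo-6-methylhept-4-ene | CCC(O[Si](C)(C)C(C)(C)C)/C(I)=C\[C@@H](C)CO[Si](C)(C)C(C)(C)C | intermediate
23 | alkenyllithium from 22 (Li in place of I, same geometry) | CCC(O[Si](C)(C)C(C)(C)C)/C([Li])=C\[C@@H](C)CO[Si](C)(C)C(C)(C)C | intermediate
24 | lithium (E)-enolate (OLi in place of I, same geometry) | CCC(O[Si](C)(C)C(C)(C)C)/C(O[Li])=C\[C@@H](C)CO[Si](C)(C)C(C)(C)C | intermediate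
25 | (4E,6R)-3,7-bis[(tert-butyldimethylsilyl)oxy]-6-methylhept-4-en-4-yl methyl carbonate | CCC(O[Si](C)(C)C(C)(C)C)/C(OC(=O)OC)=C\[C@@H](C)CO[Si](C)(C)C(C)(C)C | intermediate
26 | (4E,6R)-3,7-dihydroxy-6-methylhept-4-en-4-yl methyl carbonate | CCC(O)/C(OC(=O)OC)=C\[C@@H](C)CO | intermediate
27 | (4E,6R)-7-hydroxy-6-methyl-3-oxohept-4-en-4-yl methyl carbonate | CCC(=O)/C(OC(=O)OC)=C\[C@@H](C)CO | intermediate
28 | (4E,6R)-7-iodo-6-methyl-3-oxohept-4-en-4-yl methyl carbonate | CCC(=O)/C(OC(=O)OC)=C\[C@@H](C)CI | intermediate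
29 | alkylzinc iodide from 28 | CCC(=O)/C(OC(=O)OC)=C\[C@@H](C)C[Zn]I | intermediate
30 | (4E,6S,8E,10E)-13-[4-(furan-3-ylmethyl)furan-3-yl]-6,10-dimethyl-3-oxotrideca-4,8,10-trien-4-yl methyl carbonate | CCC(=O)/C(OC(=O)OC)=C\[C@@H](C)C/C=C/C(C)=C/CCc1cocc1Cc1ccoc1 | intermediate
31 | lithium α′-enolate of 30 | CC=C(O[Li])/C(OC(=O)OC)=C\[C@@H](C)C/C=C/C(C)=C/CCc1cocc1Cc1ccoc1 | intermediate
32 | lithium tetronate of 33 | CC1=C(O[Li])/C(=C\[C@@H](C)C/C=C/C(C)=C/CCc2cocc2Cc2ccoc2)OC1=O | intermediate
33 | (5E)-5-{(2S,4E,6E)-9-[4-(furan-3-ylmethyl)furan-3-yl]-2,6-dimethylnona-4,6-dien-1-ylidene}-4-hydroxy-3-methylfuran-2(5H)-one | CC1=C(O)/C(=C\[C@@H](C)C/C=C/C(C)=C/CCc2cocc2Cc2ccoc2)OC1=O | target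

**Count and risks**

Total step count: 18. Longest linear sequence: 12 steps (steps 7 to 18, from 13).

Steps most likely to fail:

1. Step 18 (Proposed new method). The base may take the γ-hydrogen at C7 instead of the α′-hydrogen, which would erase the stereocentre and the alkene geometry. The enolate oxygen may attack the carbonate, and reopening of the resulting cyclic carbonate by methoxide could move the acyl group to the other enol oxygen and lead to closure at C6. Methoxide may also simply cleave the enol carbonate.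
 Fallback (known chemistry): it sets out from 15, closes the tetronic ring at C3–C4 by Dieckmann cyclisation of an enol ester, with the 5E geometry enforced by a temporary six-membered lactone, and comes back at 33.
 - Horner–Wadsworth–Emmons reaction of 15 with methyl 2-[(tert-butyldimethylsilyl)oxy]-2-(dimethoxyphosphoryl)acetate (LiN(SiMe3)2, THF) should give methyl (4R)-2,5-bis[(tert-butyldimethylsilyl)oxy]-4-methylpent-2-enoate F1 as an E/Z mixture of no consequence.
 - Aqueous HF in MeCN removes both silyl groups; the hydroxy α-keto ester lactonises and enolises inside the ring to (5R)-3-hydroxy-5-methyl-5,6-dihydro-2H-pyran-2-one F2, whose enol double bond is endocyclic and therefore cis.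
 - Propanoyl chloride and Et3N give (5R)-5-methyl-2-oxo-5,6-dihydro-2H-pyran-3-yl propanoate F3.
 - LiN(SiMe3)2 at −78 °C lets the propanoate enolate attack the lactone carbonyl; the six-membered ring opens and the five-membered one forms, giving (5E)-4-hydroxy-5-[(2R)-3-hydroxy-2-methylpropylidene]-3-methylfuran-2(5H)-one F4.
 - Chloromethyl methyl ether and i-Pr2NEt protect the acidic enol as (5E)-5-[(2R)-3-hydroxy-2-methylpropylidene]-4-(methoxymethoxy)-3-methylfuran-2(5H)-one F5.
 - PPh3, I2 and imidazole give (5E)-5-[(2R)-3-iodo-2-methylpropylidene]-4-(methoxymethoxy)-3-methylfuran-2(5H)-one F6.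
 - Zn insertion and Pd(PPh3)4 coupling with 12 give (5E)-5-{(2S,4E,6E)-9-[4-(furan-3-ylmethyl)furan-3-yl]-2,6-dimethylnona-4,6-dien-1-ylidene}-4-(methoxymethoxy)-3-methylfuran-2(5H)-one F7.
 - Pyridinium p-toluenesulfonate in MeOH removes the acetal to give 33.

2. Step 13. The alkenyllithium may lose its geometry or eliminate the neighbouring silyloxy group, oxygen transfer may be incomplete, or the enolate may be acylated on carbon.
 Fallback: it sets out from 22, makes the C–O bond by copper-mediated coupling of a boron reagent, and comes back at 25 through 24.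
 - Borylation of 22 (PdCl2(PPh3)2, PPh3, KOPh, bis(pinacolato)diboron, toluene, 50 °C) should give (4Z,6R)-3,7-bis[(tert-butyldimethylsilyl)oxy]-6-methyl-4-(4,4,5,5-tetramethyl-1,3,2-dioxaborolan-2-yl)hept-4-ene F8 with retention.
 - KHF2 in aqueous MeOH gives potassium [(4Z,6R)-3,7-bis[(tert-butyldimethylsilyl)oxy]-6-methylhept-4-en-4-yl]trifluoroborate F9.
 - Oxidative coupling with acetic acid (Cu(OAc)2, 4-(dimethylamino)pyridine, O2, 4 Å sieves, MeCN) gives (4E,6R)-3,7-bis[(tert-butyldimethylsilyl)oxy]-6-methylhept-4-en-4-yl acetate F10 with retention.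
 - MeLi (2 equiv, THF, −78 °C) cleaves the enol acetate to 24, which ClCO2Me traps as 25.

3. Step 14. Once the neighbouring hydroxyl is free, the methoxycarbonyl group may migrate from the enol oxygen to it, or close to a cyclic carbonate with loss of methanol, before step 15 removes that hydroxyl.
 Fallback: it sets out from 21, carries C4 as a ketal so that no free hydroxyl ever stands next to the enol carbonate, and comes back at 27.
 - Dess–Martin oxidation of 21 gives (4E,6R)-7-[(tert-butyldimethylsilyl)oxy]-4-iodo-6-methylhept-4-en-3-one F11.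
 - 1,2-Bis(trimethylsilyloxy)ethane with catalytic Me3SiOSO2CF3 (CH2Cl2, −78 °C) gives tert-butyl{[(2R,3E)-4-(2-ethyl-1,3-dioxolan-2-yl)-4-iodo-2-methylbut-3-en-1-yl]oxy}dimethylsilane F12.
 - The sequence of step 13 (t-BuLi; LiOOt-Bu; ClCO2Me) gives (1E,3R)-4-[(tert-butyldimethylsilyl)oxy]-1-(2-ethyl-1,3-dioxolan-2-yl)-3-methylbut-1-en-1-yl methyl carbonate F13.
 - Aqueous HF in MeCN followed by 0.5 M HCl in THF removes the silyl ether and the ketal to give 27.

Further compounds
F1 | step 18 | methyl (4R)-2,5-bis[(tert-butyldimethylsilyl)oxy]-4-methylpent-2-enoate (E/Z mixture) | COC(=O)C(O[Si](C)(C)C(C)(C)C)=C[C@@H](C)CO[Si](C)(C)C(C)(C)C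
F2 | step 18 | (5R)-3-hydroxy-5-methyl-5,6-dihydro-2H-pyran-2-one | OC1=C[C@@H](C)COC1=O
F3 | step 18 | (5R)-5-methyl-2-oxo-5,6-dihydro-2H-pyran-3-yl propanoate | CCC(=O)OC1=C[C@@H](C)COC1=O
F4 | step 18 | (5E)-4-hydroxy-5-[(2R)-3-hydroxy-2-methylpropylidene]-3-methylfuran-2(5H)-one | CC1=C(O)/C(=C\[C@@H](C)CO)OC1=O
F5 | step 18 | (5E)-5-[(2R)-3-hydroxy-2-methylpropylidene]-4-(methoxymethoxy)-3-methylfuran-2(5H)-one | CC1=C(OCOC)/C(=C\[C@@H](C)CO)OC1=O
F6 | step 18 | (5E)-5-[(2R)-3-iodo-2-methylpropylidene]-4-(methoxymethoxy)-3-methylfuran-2(5H)-one | CC1=C(OCOC)/C(=C\[C@@H](C)CI)OC1=O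
F7 | step 18 | (5E)-5-{(2S,4E,6E)-9-[4-(furan-3-ylmethyl)furan-3-yl]-2,6-dimethylnona-4,6-dien-1-ylidene}-4-(methoxymethoxy)-3-methylfuran-2(5H)-one | CC1=C(OCOC)/C(=C\[C@@H](C)C/C=C/C(C)=C/CCc2cocc2Cc2ccoc2)OC1=O
F8 | step 13 | (4Z,6R)-3,7-bis[(tert-butyldimethylsilyl)oxy]-6-methyl-4-(4,4,5,5-tetramethyl-1,3,2-dioxaborolan-2-yl)hept-4-ene | CCC(O[Si](C)(C)C(C)(C)C)/C(B1OC(C)(C)C(C)(C)O1)=C\[C@@H](C)CO[Si](C)(C)C(C)(C)C
F9 | step 13 | potassium [(4Z,6R)-3,7-bis[(tert-butyldimethylsilyl)oxy]-6-methylhept-4-en-4-yl]trifluoroborate | CCC(O[Si](C)(C)C(C)(C)C)/C([B-](F)(F)F)=C\[C@@H](C)CO[Si](C)(C)C(C)(C)C.[K+]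
F10 | step 13 | (4E,6R)-3,7-bis[(tert-butyldimethylsilyl)oxy]-6-methylhept-4-en-4-yl acetate | CCC(O[Si](C)(C)C(C)(C)C)/C(OC(C)=O)=C\[C@@H](C)CO[Si](C)(C)C(C)(C)C
F11 | step 14 | (4E,6R)-7-[(tert-butyldimethylsilyl)oxy]-4-iodo-6-methylhept-4-en-3-one | CCC(=O)/C(I)=C\[C@@H](C)CO[Si](C)(C)C(C)(C)C
F12 | step 14 | tert-butyl{[(2R,3E)-4-(2-ethyl-1,3-dioxolan-2-yl)-4-iodo-2-methylbut-3-en-1-yl]oxy}dimethylsilane | CCC1(OCCO1)/C(I)=C\[C@@H](C)CO[Si](C)(C)C(C)(C)C
F13 | step 14 | (1E,3R)-4-[(tert-butyldimethylsilyl)oxy]-1-(2-ethyl-1,3-dioxolan-2-yl)-3-methylbut-1-en-1-yl methyl carbonate | CCC1(OCCO1)/C(OC(=O)OC)=C\[C@@H](C)CO[Si](C)(C)C(C)(C)C
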